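## Retrosynthetic overview

- **Numbering and feature:** tetralone C1 (C=O) to C8a; ring A = C1-C2-C3-C4-C4a-C8a; ring B = C4a-C5-C6-C7-C8-C8a; naphthyl atoms primed. Ring A holds the only stereocentre, the doubly benzylic C4-H between C4a and C1'. Its carbonyl carbon C1 sits on C8a directly beside the C8 oxygen, so ring A is the six-membered ring of a benzo-fused [4+2] adduct.
- **Disconnection 1 (ring A, the only ring formed):** C1-C2 and C3-C4 are cut together. This gives a 2,3-dioxygenated 6-(naphthylmethyl)benzaldehyde, used as its light-generated dienol C1=C8a-C4a=C4, and an acryloyl imide whose acyl carbon on C2 later leaves as CO2.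
- **Disconnection 2:** C4-C4a (sp3-sp2 Suzuki-Miyaura) gives a naphthylmethyl boronate (three steps from 5-methoxynaphthalen-1-ol) and 2,3-bis(benzyloxy)-6-bromobenzaldehyde (two steps from 2,3-dihydroxybenzaldehyde). The naphthalene and ring B are bought.
- **End game:** imide to benzyl ester, C1 carbinol to ketone, then one hydrogenolysis that removes four benzyl groups and lets the β-keto acid lose CO2.

Key step: step 7

Assumption: one enantiomer of the TADDOLate, chosen by trial, is taken to expose the dienol face that leads to (4S); the sense of induction has to be checked on 13, and both ligand enantiomers are equally available.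

## Route

Step 1
Reactants: 1 5-methoxynaphthalen-1-ol
Product: 2 4-bromo-5-methoxynaphthalen-1-ol
Conditions: NBS (1.0 equiv), MeCN, −20 → 0 °C, dark
Reagents that add atoms: N-bromosuccinimide, O=C1CCC(=O)N1Br
Why: Electrophilic aromatic bromination under the para-selective NBS/MeCN protocol for naphthols should hit C4, because the free hydroxyl activates its own ring far more than the methoxy group activates the other ring, C4 is the α-position para to it, and a peri methoxy group is known not to block para attack in 1,5-dialkoxynaphthalenes.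

Step 2
Reactants: 2 4-bromo-5-methoxynaphthalen-1-ol
Product: 3 1-(benzyloxy)-4-bromo-5-methoxynaphthalene
Conditions: BnBr, K2CO3, DMF, rt
Reagents that add atoms: benzyl bromide, BrCc1ccccc1
Why: Williamson ether synthesis on the naphtholate is unproblematic and removes the acidic, oxidation-prone OH before the organolithium step.

Step 3
Reactants: 3 1-(benzyloxy)-4-bromo-5-methoxynaphthalene
Product: 6 2-{[4-(benzyloxy)-8-methoxynaphthalen-1-yl]methyl}-4,4,5,5-tetramethyl-1,3,2-dioxaborolane, via aryllithium 4 (not isolated), via chloromethylboronate complex 5 (not isolated)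
Conditions: n-BuLi, THF, −78 °C; ClCH2Bpin, −78 °C → rt
Reagents that add atoms: 2-(chloromethyl)-4,4,5,5-tetramethyl-1,3,2-dioxaborolane, ClCB1OC(C)(C)C(C)(C)O1
Why: Bromine-lithium exchange at −78 °C is faster than any attack on the benzyl ether, and the aryllithium adds to boron to give an ate complex whose aryl group migrates to carbon with loss of chloride on warming (Matteson homologation), placing the future C4 methylene on C1'.

Step 4
Reactants: 7 2,3-dihydroxybenzaldehyde
Product: 8 2,3-bis(benzyloxy)benzaldehyde
Conditions: BnBr (2.4 equiv), K2CO3, DMF, 60 °C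
Reagents that add atoms: benzyl bromide, BrCc1ccccc1
Why: Double Williamson etherification, with gentle heating to overcome the hydrogen bond between the C2 hydroxyl and the formyl group.

Step 5
Reactants: 8 2,3-bis(benzyloxy)benzaldehyde
Product: 9 2,3-bis(benzyloxy)-6-bromobenzaldehyde
Conditions: NBS, DMF, rt, dark
Reagents that add atoms: N-bromosuccinimide, O=C1CCC(=O)N1Br
Why: Electrophilic aromatic bromination goes para to the C3 oxygen (C6), as known for 2,3-dialkoxybenzaldehydes, because the C2 alkoxy group is flanked on both sides and twisted out of conjugation, while the dark polar medium suppresses radical attack on the OCH2Ph groups.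

Step 6
Reactants: 6 2-{[4-(benzyloxy)-8-methoxynaphthalen-1-yl]methyl}-4,4,5,5-tetramethyl-1,3,2-dioxaborolane; 9 2,3-bis(benzyloxy)-6-bromobenzaldehyde
Product: 10 2,3-bis(benzyloxy)-6-{[4-(benzyloxy)-8-methoxynaphthalen-1-yl]methyl}benzaldehyde
Conditions: Pd(OAc)2 (5 mol %), SPhos (10 mol %), K3PO4 (3 equiv), toluene/H2O (10:1), 80 °C
Reagents that add atoms: none
Why: Suzuki-Miyaura sp3-sp2 coupling of primary benzylic pinacol boronates with aryl bromides is established, the ortho-formyl group speeds oxidative addition and needs no protection, the bulky electron-rich phosphine helps transmetallation, and the benzylic palladium species has no β-hydrogen to lose.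

Step 7
Reactants: 10 2,3-bis(benzyloxy)-6-{[4-(benzyloxy)-8-methoxynaphthalen-1-yl]methyl}benzaldehyde; 11 3-acryloyl-1,3-oxazolidin-2-one
Product: 13 3-{[(1S,2S,4S)-7,8-bis(benzyloxy)-4-[4-(benzyloxy)-8-methoxynaphthalen-1-yl]-1-hydroxy-1,2,3,4-tetrahydronaphthalen-2-yl]carbonyl}-1,3-oxazolidin-2-one (OH, acyl and naphthyl all cis), via outward-outward dienol 12 (not isolated)
Conditions: Ti(OiPr)4 (1.5 equiv), TADDOL (1.6 equiv, the enantiomer that leads to the 4S series), 4 Å MS, toluene, rt, 1 h; then 10, 11 (3 equiv), degassed, hν (365 nm LED), 0 °C; aq NaHCO3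
Reagents that add atoms: none
Why: Light at 365 nm, where only the formyl chromophore of 10 absorbs, leads through intersystem crossing and a 1,5-hydrogen shift from the doubly benzylic C4 methylene to a triplet biradical that relaxes to dienol 12 (diene C1=C8a-C4a=C4, OH and naphthyl both outward), whose oxygen exchanges onto the titanium TADDOLate that also binds imide 11. The closest known reaction type is the titanium-templated enantioselective photoenolisation/Diels-Alder reaction of electron-rich 2-alkylbenzaldehydes, backed by the classical photoenol cycloadditions of 2-benzylbenzaldehydes that lead to aryltetralins. Ring A closes in an intermolecular, suprafacial endo [4+2] that forms C1-C2 and C3-C4 in one event and returns ring B to aromaticity. C1 and C4 become cis because both diene termini carry their substituent outward, C2 becomes cis to the C1 hydroxyl because the imide carbonyl lies endo under the diene and is tied to the same titanium as the dienol oxygen, and the absolute sense (4S, the only centre that is kept) comes from the TADDOLate aryl groups covering one face of the bound dienol. The step needs regioselectivity (acyl group on C2, not C3), which the stronger donor at C1 (ortho rule) and the O-Ti-O=C bridge secure, and face selectivity at C4, which rests on the ligand. In the substrate the C8 benzyloxy group turns the formyl oxygen toward the C4 methylene by dipole avoidance, the weak diarylmethane C-H speeds the hydrogen shift, and the peri C8' methoxy group makes an inward naphthyl untenable.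

Step 8
Reactants: 13 the all-cis hydroxy imide
Product: 14 benzyl (1S,2S,4S)-7,8-bis(benzyloxy)-4-[4-(benzyloxy)-8-methoxynaphthalen-1-yl]-1-hydroxy-1,2,3,4-tetrahydronaphthalene-2-carboxylate
Conditions: BnOH (2 equiv), n-BuLi (1.5 equiv), THF, −78 → 0 °C; then 13, 0 °C; AcOH quench
Reagents that add atoms: benzyl alcohol (used as its lithium alkoxide), OCc1ccccc1
Why: Alkoxide transesterification of an N-acyloxazolidinone attacks the more electrophilic exocyclic carbonyl, is placed before the oxidation because a β-keto imide would rest as an unreactive enolate under basic cleavage, leaves the non-acidic C4-H untouched, and any retro-aldol/aldol scrambling could touch only C1 and C2, which are erased later.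

Step 9
Reactants: 14 the hydroxy benzyl ester
Product: 15 benzyl (4S)-7,8-bis(benzyloxy)-4-[4-(benzyloxy)-8-methoxynaphthalen-1-yl]-1-oxo-1,2,3,4-tetrahydronaphthalene-2-carboxylate (C2 mobile through the enol)
Conditions: Dess-Martin periodinane, CH2Cl2, 0 °C → rt
Reagents that add atoms: none
Why: Dess-Martin oxidation converts the secondary benzylic alcohol under mild conditions that spare benzyl ethers and the electron-rich naphthalene, removing the C1 centre and making C2 stereochemically irrelevant while C4 is not involved.

Step 10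
Reactants: 15 the β-keto benzyl ester
Product: 17 (4S)-7,8-dihydroxy-4-(4-hydroxy-8-methoxynaphthalen-1-yl)-3,4-dihydronaphthalen-1(2H)-one, via triphenolic keto acid 16 (not isolated)
Conditions: H2 (1 atm), 10 % Pd/C, EtOAc/MeOH, rt; filtration under Ar, then 40 °C
Reagents that add atoms: none
Why: Catalytic hydrogenolysis cleaves the three aryl benzyl ethers and the benzyl ester, the freed β-keto acid decarboxylates through its cyclic six-membered transition state on gentle warming, and the aryl methyl ether, the hydrogen-bonded C1 ketone and the C4 centre should survive at 1 atm if the reaction is stopped at full debenzylation and the catechol is kept under argon.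

## Compound list

1 | 5-methoxynaphthalen-1-ol | COc1cccc2c(O)cccc12 | starting material
2 | 4-bromo-5-methoxynaphthalen-1-ol | COc1cccc2c(O)ccc(Br)c12 | intermediate
3 | 1-(benzyloxy)-4-bromo-5-methoxynaphthalene | COc1cccc2c(OCc3ccccc3)ccc(Br)c12 | intermediate
4 | [4-(benzyloxy)-8-methoxynaphthalen-1-yl]lithium (formed in the flask) | COc1cccc2c(OCc3ccccc3)ccc([Li])c12 | intermediate
5 | lithium [4-(benzyloxy)-8-methoxynaphthalen-1-yl](chloromethyl)(pinacolato)borate (formed in the flask) | [Li+].COc1cccc2c(OCc3ccccc3)ccc([B-]3(CCl)OC(C)(C)C(C)(C)O3)c12 | intermediate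
6 | 2-{[4-(benzyloxy)-8-methoxynaphthalen-1-yl]methyl}-4,4,5,5-tetramethyl-1,3,2-dioxaborolane | COc1cccc2c(OCc3ccccc3)ccc(CB3OC(C)(C)C(C)(C)O3)c12 | intermediate
7 | 2,3-dihydroxybenzaldehyde | O=Cc1cccc(O)c1O | starting material
8 | 2,3-bis(benzyloxy)benzaldehyde | O=Cc1cccc(OCc2ccccc2)c1OCc1ccccc1 | intermediate
9 | 2,3-bis(benzyloxy)-6-bromobenzaldehyde | O=Cc1c(Br)ccc(OCc2ccccc2)c1OCc1ccccc1 | intermediate
10 | 2,3-bis(benzyloxy)-6-{[4-(benzyloxy)-8-methoxynaphthalen-1-yl]methyl}benzaldehyde | COc1cccc2c(OCc3ccccc3)ccc(Cc3ccc(OCc4ccccc4)c(OCc4ccccc4)c3C=O)c12 | intermediate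
11 | 3-acryloyl-1,3-oxazolidin-2-one | C=CC(=O)N1CCOC1=O | starting material
12 | hydroxy-o-quinodimethane of 10: [2,3-bis(benzyloxy)-6-{[4-(benzyloxy)-8-methoxynaphthalen-1-yl]methylidene}cyclohexa-2,4-dien-1-ylidene]methanol, OH cis to C8 and naphthyl cis to C5 (both outward; formed in the flask) | O/C=C1\C(OCc2ccccc2)=C(OCc2ccccc2)C=C/C1=C\c1ccc(OCc2ccccc2)c2cccc(OC)c12 | intermediate
13 | 3-{[(1S,2S,4S)-7,8-bis(benzyloxy)-4-[4-(benzyloxy)-8-methoxynaphthalen-1-yl]-1-hydroxy-1,2,3,4-tetrahydronaphthalen-2-yl]carbonyl}-1,3-oxazolidin-2-one | COc1cccc2c(OCc3ccccc3)ccc([C@@H]3C[C@H](C(=O)N4CCOC4=O)[C@H](O)c4c3ccc(OCc3ccccc3)c4OCc3ccccc3)c12 | intermediate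
14 | benzyl (1S,2S,4S)-7,8-bis(benzyloxy)-4-[4-(benzyloxy)-8-methoxynaphthalen-1-yl]-1-hydroxy-1,2,3,4-tetrahydronaphthalene-2-carboxylate | COc1cccc2c(OCc3ccccc3)ccc([C@@H]3C[C@H](C(=O)OCc4ccccc4)[C@H](O)c4c3ccc(OCc3ccccc3)c4OCc3ccccc3)c12 | intermediate
15 | benzyl (4S)-7,8-bis(benzyloxy)-4-[4-(benzyloxy)-8-methoxynaphthalen-1-yl]-1-oxo-1,2,3,4-tetrahydronaphthalene-2-carboxylate (C2 not defined) | COc1cccc2c(OCc3ccccc3)ccc([C@@H]3CC(C(=O)OCc4ccccc4)C(=O)c4c3ccc(OCc3ccccc3)c4OCc3ccccc3)c12 | intermediate
16 | (4S)-7,8-dihydroxy-4-(4-hydroxy-8-methoxynaphthalen-1-yl)-1-oxo-1,2,3,4-tetrahydronaphthalene-2-carboxylic acid (C2 not defined; formed in the flask) | COc1cccc2c(O)ccc([C@@H]3CC(C(=O)O)C(=O)c4c3ccc(O)c4O)c12 | intermediate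
17 | (4S)-7,8-dihydroxy-4-(4-hydroxy-8-methoxynaphthalen-1-yl)-3,4-dihydronaphthalen-1(2H)-one | COc1cccc2c(O)ccc([C@@H]3CCC(=O)c4c3ccc(O)c4O)c12 | target

## Step count and risks

Total step count: 10. Longest linear sequence: 8 (steps 1-3 and 6-10).

### Steps most likely to fail

**Step 7.**
- **What may go wrong:** exothermic triplet energy transfer from the excited formyl group to the dialkoxynaphthalene, only one CH2 away, may outrun the 1,5-hydrogen shift, so that dienol formation is starved. Hydrogen abstraction from the C8 OCH2Ph group and incomplete face discrimination are smaller leaks.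
- **Fallback** (the dienol is made in the dark by cheletropic loss of SO2), from 10 back to 13:
  - 10 is acetalised (ethylene glycol, cat. p-TsOH, toluene, water separator) to the dioxolane F1.
  - n-BuLi in THF at −40 °C removes one doubly benzylic C4 proton (lateral lithiation helped by the acetal oxygens). SO2 traps the anion as the lithium sulfinate F2.
  - Dilute aqueous HCl in THF frees the aldehyde, onto which the sulfinic acid adds to give the cyclic α-hydroxy sulfone F3. It belongs to the 1-hydroxy-3-aryl-1,3-dihydro-2-benzothiophene 2,2-dioxides, which are known thermal stores of hydroxy-o-quinodimethanes in aryltetralin synthesis.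
  - Heated at about 80 °C in toluene under an argon sweep with 11 and the titanium TADDOLate of step 7, F3 should lose SO2 in a disrotatory cheletropic step.
  - The carbinol centre equilibrates by ring-chain tautomerism, so the cis isomer, which opens to dienol 12, is drained, and the same templated [4+2] should give 13.
  - F3 is racemic but 12 is achiral, so the ligand still sets C4.

**Step 1.**
- **What may go wrong:** attack at C2 or on the methoxy ring (C8), double bromination, or oxidation of the naphthol to the quinone.
- **Fallback** (symmetry instead of competition, the two oxygens being told apart afterwards through an acceptor group), from 1 back to 6: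
  - Methylation (MeI, K2CO3, acetone) gives 1,5-dimethoxynaphthalene F4, in which the two para α-positions are equivalent.
  - Vilsmeier-Haack formylation (POCl3, DMF, 90 °C) gives 4,8-dimethoxy-1-naphthaldehyde F5.
  - EtSNa in DMF at 110 °C should cleave only the C4 methyl ether, since only that oxygen is conjugated with the formyl group (para, vinylogous ester) whereas the peri C8 oxygen is not. This gives 4-hydroxy-8-methoxy-1-naphthaldehyde F6.
  - Benzylation (BnBr, K2CO3, DMF) gives 4-(benzyloxy)-8-methoxy-1-naphthaldehyde F7, and TsNHNH2 in MeOH gives the N-tosylhydrazone F8.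
  - NaH and then pinacolborane in toluene at 90-110 °C give 6 by Bamford-Stevens formation of the aryldiazomethane F9, addition to boron, and a 1,2-hydride shift with loss of N2.

**Step 6.**
- **What may go wrong:** slow transmetallation of the peri-hindered benzylic boronate, so that protodeboronation and homocoupling consume it.
- **Fallback** (polarity reversal: η3-naphthylmethylpalladium electrophile and sp2 boronate), from 6 and 9 back to 10:
  - NaBO3·4H2O in THF/H2O oxidises 6 to the naphthylmethanol F10.
  - ClCO2Me/pyridine gives the methyl carbonate F11, which should be storable, unlike the corresponding halide.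
  - Miyaura borylation of 9 (B2pin2, PdCl2(dppf), KOAc, dioxane, 90 °C) gives the formylaryl boronate F12.
  - Suzuki-Miyaura coupling of the benzylic carbonate F11 with F12 ([Pd(η3-C3H5)Cl]2, 1,5-bis(diphenylphosphino)pentane, K2CO3, DMF, 80 °C) should give 10.

## Further compounds

F1 | step 7 | 2-[2,3-bis(benzyloxy)-6-{[4-(benzyloxy)-8-methoxynaphthalen-1-yl]methyl}phenyl]-1,3-dioxolane | COc1cccc2c(OCc3ccccc3)ccc(Cc3ccc(OCc4ccccc4)c(OCc4ccccc4)c3C3OCCO3)c12
F2 | step 7 | lithium [3,4-bis(benzyloxy)-2-(1,3-dioxolan-2-yl)phenyl][4-(benzyloxy)-8-methoxynaphthalen-1-yl]methanesulfinate (racemic) | COc1cccc2c(OCc3ccccc3)ccc(C(c3ccc(OCc4ccccc4)c(OCc4ccccc4)c3C3OCCO3)S(=O)[O-])c12.[Li+]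
F3 | step 7 | 6,7-bis(benzyloxy)-3-[4-(benzyloxy)-8-methoxynaphthalen-1-yl]-1-hydroxy-1,3-dihydro-2-benzothiophene 2,2-dioxide (racemic, carbinol centre mobile) | COc1cccc2c(OCc3ccccc3)ccc(C3c4ccc(OCc5ccccc5)c(OCc5ccccc5)c4C(O)S3(=O)=O)c12
F4 | step 1 | 1,5-dimethoxynaphthalene | COc1cccc2c(OC)cccc12
F5 | step 1 | 4,8-dimethoxy-1-naphthaldehyde | COc1cccc2c(OC)ccc(C=O)c12
F6 | step 1 | 4-hydroxy-8-methoxy-1-naphthaldehyde | COc1cccc2c(O)ccc(C=O)c12
F7 | step 1 | 4-(benzyloxy)-8-methoxy-1-naphthaldehyde | COc1cccc2c(OCc3ccccc3)ccc(C=O)c12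
F8 | step 1 | (E)-N'-{[4-(benzyloxy)-8-methoxynaphthalen-1-yl]methylidene}-4-methylbenzenesulfonohydrazide | COc1cccc2c(OCc3ccccc3)ccc(/C=N/NS(=O)(=O)c3ccc(C)cc3)c12
F9 | step 1 | 1-(benzyloxy)-4-(diazomethyl)-5-methoxynaphthalene | COc1cccc2c(OCc3ccccc3)ccc(C=[N+]=[N-])c12
F10 | step 6 | [4-(benzyloxy)-8-methoxynaphthalen-1-yl]methanol | COc1cccc2c(OCc3ccccc3)ccc(CO)c12
F11 | step 6 | [4-(benzyloxy)-8-methoxynaphthalen-1-yl]methyl methyl carbonate | COc1cccc2c(OCc3ccccc3)ccc(COC(=O)OC)c12
F12 | step 6 | 2,3-bis(benzyloxy)-6-(4,4,5,5-tetramethyl-1,3,2-dioxaborolan-2-yl)benzaldehyde | O=Cc1c(B2OC(C)(C)C(C)(C)O2)ccc(OCc2ccccc2)c1OCc1ccccc1
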